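The autumn run, charged with more X than summer, ended with less E, 60.2% against 68.2%, although nearly all X had reacted in both.

in all of them: Q 170 mM (held)
- summer: X 0.54 M; run made earlier
- autumn: X 1.2 M; run made earlier
- flask: X 0.80 M; time 2.5 h

| run | time / h | E / % | X / % |
|---|---|---|---|
| summer | 0.200 | 17.6 | 72.1 |
| summer | 0.500 | 42.0 | 44.9 |
| summer | 1.00 | 59.1 | 18.8 |
| summer | 2.50 | 68.2 | 1.9 |
| autumn | 0.333 | 26.7 | 61.5 |
| autumn | 0.833 | 47.0 | 26.7 |
| autumn | 1.50 | 56.7 | 6.9 |
| autumn | 2.50 | 60.2 | 0.8 |

(readings scatter by 1 percentage point)

1. the E standing at 2.5 h, as a percentage of the X charged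
2. the change that raises the amount of E at 2.5 h, in percent of the X charged most ("none" if none brings more than 2 percentage points) (teal / blue / none)
3. amount of E at 2.5 h, in percent of the X charged, after blue

- teal: doubling the transfer coefficient of Q, all else as stated
- blue: doubling the saturation concentration of Q, all else as stated

- the analysis behind the earlier runs scatters by 1 percentage point, standard deviation
- at the start none of Q is in solution

How much of the reacted X becomes E? Take the loss ratio ρ as the charged X standing neither as X nor as E, divided by the E standing. The final readings give ρ = 0.438 for summer and 0.648 for autumn, a rise of 0.317 M⁻¹ with charge. A straight line gives this flask ρ = 0.521: its loss ratio, charged X standing elsewhere per unit of E standing. With X left at 1.35%, the mean of the two runs, this reckoning shares the reacted X between E and the rest in that ratio and gives 64.9% of E at 2.5 h.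

Does the gas matter? The first-order constant of X read from the autumn run rises from 1.46 h⁻¹ to 2.03 h⁻¹, which reads as dissolved Q lagging early and then catching up. Teal can act on that lag, whereas blue raises the level dissolved Q approaches. If E alone consumes dissolved Q, blue takes ρ to 0.260, half of the value above, and this reckoning gives 78.3%.

The forecast gives 65%, blue, and 70% after blue, lower than this reckoning, and it notes that “E formation looks oddly insensitive to Q”.

The flask gives 65.2% of E. Teal adds 0.85 percentage points and blue 13 points, reaching 78.7%, so the better change is blue.

    X → Z (k = 8.30 × 10⁻⁵ s⁻¹)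
    X + E → L (k = 1.40 × 10⁻⁴ M⁻¹ s⁻¹)
    Q ⇌ D, rate k3*(csat - [D]) (kL = 0.0120 s⁻¹)
    X + D → E (k = 0.00220 M⁻¹ s⁻¹)

With 1.1% of X left, the flask's ρ is 0.516. At 2.50 h, X + D → E uses X 4.5 times as fast as X → Z, with D at 0.170 M. This ratio, a selectivity factor, is proportional to D. The neighbour flask charged with 0.32 M of X lies below the summer charge, where the line gives ρ = 0.369; with 1.4% of X left, that means 72.0% of E, and the neighbour holds 73.4%.

All runs stem from a simulated flask for substances that don't exist, and the scatter is random.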